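**Retrosynthetic overview** (C8 = carbinol carbon, C9 = its CH2 neighbour, C10=C11 = Z alkene, C12 = 1,1-disubstituted diene carbon)
1. C11–C12: Suzuki–Miyaura coupling of a (Z)-chloroalkene with a 2-boryl-1-alkene made in the flask from methyl (3-iodobut-3-enyl)carbamate.
2. C8–C9 (key bond): thiazolyl aldehyde plus an (S)-1-chloroallylboronate, a chiral homoenolate (d3) equivalent. Two acceptor carbons are joined, and one step sets C8 (R), the Z alkene and the coupling handle.
3. The aldehyde comes from a nitrile. The skipped diene comes from a 4-(chloromethyl)thiazole and an (E)-penta-1,4-dienylzirconocene.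
4. The only ring, the thiazole, is formed first (Hantzsch) from the monothioamide of dimethylmalononitrile and 1,3-dichloroacetone.

Assumption: pent-1-en-4-yne, dibutyl vinylboronate, (1R,2R)-1,2-dicyclohexylethane-1,2-diol and but-3-yn-1-amine hydrochloride are taken as catalogue chemicals.

**Step 1**
Reactants: 1 dimethylmalononitrile (2,2-dimethylpropanedinitrile)
Product: 2 2-cyano-2-methylpropanethioamide
Conditions: (NH4)2S (20% aq., 1.0 equiv), MeOH, 0 °C to rt, 16 h
Reagents that add atoms: ammonium sulfide, [NH4+].[NH4+].[S-2]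
Why: Nitrile thiolysis (hydrosulfide addition), the reaction that turns malononitrile into cyanothioacetamide; the geminal nitrile activates the first addition, and the resulting thioamide is a much weaker activator, so one equivalent of sulfide stops at the monothioamide.

**Step 2**
Reactants: 2 2-cyano-2-methylpropanethioamide; 3 1,3-dichloroacetone
Product: 5 2-[4-(chloromethyl)-1,3-thiazol-2-yl]-2-methylpropanenitrile, via hydroxythiazoline adduct 4 (not isolated)
Conditions: acetone, reflux, 6 h; aq. NaHCO3 work-up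
Reagents that add atoms: none
Why: Hantzsch thiazole synthesis, in which sulfur displaces one chloride, nitrogen closes onto the ketone, and the HCl formed dehydrates the hydroxythiazoline, leaving the second CH2Cl group as the C4 handle.

**Step 3**
Reactants: 6 pent-1-en-4-yne; 5 2-[4-(chloromethyl)-1,3-thiazol-2-yl]-2-methylpropanenitrile
Product: 8 2-{4-[(2E)-hexa-2,5-dien-1-yl]-1,3-thiazol-2-yl}-2-methylpropanenitrile, via alkenylzirconocene chloride 7 (not isolated)
Conditions: 6 (1.3 equiv), Cp2Zr(H)Cl (1.2 equiv), THF, rt, 30 min; then 5, Pd(PPh3)4 (5 mol%), ZnCl2 (20 mol%), THF, rt to 40 °C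
Reagents that add atoms: none
Why: Syn hydrozirconation takes the terminal alkyne in preference to the terminal alkene and gives the E alkenyl metal, which undergoes a Negishi-type cross-coupling with the benzylic-type chloride under zerovalent palladium with retention and no allylic transposition; the hydride is consumed before the nitrile is added.

**Step 4**
Reactants: 8 2-{4-[(2E)-hexa-2,5-dien-1-yl]-1,3-thiazol-2-yl}-2-methylpropanenitrile
Product: 10 2-{4-[(2E)-hexa-2,5-dien-1-yl]-1,3-thiazol-2-yl}-2-methylpropanal, via aluminium aldimine 9 (not isolated)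
Conditions: i-Bu2AlH (1.3 equiv), toluene, −78 °C, 2 h; then aq. potassium sodium tartrate, rt
Reagents that add atoms: water, O
Why: Partial reduction of a nitrile, in which a single hydride transfer gives an N-aluminated aldimine that cannot be reduced further at −78 °C and hydrolyses to the non-enolisable aldehyde; the alkenes are inert at this temperature.

**Step 5**
Reactants: 11 dibutyl vinylboronate; 12 (1R,2R)-1,2-dicyclohexylethane-1,2-diol
Product: 13 (4R,5R)-4,5-dicyclohexyl-2-ethenyl-1,3,2-dioxaborolane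
Conditions: pentane, rt, 2 h; butanol removed under vacuum (toluene azeotrope)
Reagents that add atoms: none
Why: Boronic ester transesterification driven by the chelate effect and by removal of butanol; the two diol stereocentres are carried in unchanged.

**Step 6**
Reactants: 13 (4R,5R)-4,5-dicyclohexyl-2-ethenyl-1,3,2-dioxaborolane
Product: 15 (4R,5R)-2-[(1S)-1-chloroprop-2-en-1-yl]-4,5-dicyclohexyl-1,3,2-dioxaborolane, via lithium borate complex 14 (not isolated)
Conditions: CH2Cl2 (1.5 equiv), n-BuLi (1.15 equiv), THF, −100 °C; 13; ZnCl2 (0.7 equiv), −100 °C to rt, 12 h; pentane extraction, used without distillation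
Reagents that add atoms: (dichloromethyl)lithium, [Li]C(Cl)Cl, made in the flask from dichloromethane, ClCCl
Why: Matteson homologation, in which the carbenoid adds to boron and the ZnCl2-assisted 1,2-shift of the vinyl group displaces one of the two diastereotopic chlorides under control of the C2-symmetric (R,R)-diol, which by the established rule for (R,R)-diol esters gives the (S)-α-chloro boronate in high diastereomeric purity.

**Step 7 (key step)**
Reactants: 10 2-{4-[(2E)-hexa-2,5-dien-1-yl]-1,3-thiazol-2-yl}-2-methylpropanal; 15 (4R,5R)-2-[(1S)-1-chloroprop-2-en-1-yl]-4,5-dicyclohexyl-1,3,2-dioxaborolane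
Product: 17 (3R,5Z)-6-chloro-2-{4-[(2E)-hexa-2,5-dien-1-yl]-1,3-thiazol-2-yl}-2-methylhex-5-en-3-ol, via borate ester 16 (not isolated)
Conditions: 15 (1.4 equiv), toluene (1 M), 4 Å MS, rt, 72 h; then N(CH2CH2OH)3, Et2O, rt, 2 h; chromatography
Reagents that add atoms: none
Why: The 1-chloroallylboronate is a chiral homoenolate (β-formylethyl anion, d3) equivalent, so the normally electrophilic β-carbon of a masked aldehyde bonds to the electrophilic aldehyde carbon through a closed Zimmerman–Traxler chair (Hoffmann-type α-chloroallylboration) with the aldehyde residue equatorial and the C–Cl bond axial, which transfers the S boron-bearing centre into the R carbinol and gives the Z chloroalkene (typically at least 9:1; the minor E isomer carries the S carbinol and is removed on silica).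

**Step 8**
Reactants: 18 but-3-yn-1-amine hydrochloride
Product: 19 methyl but-3-yn-1-ylcarbamate
Conditions: ClCO2Me (1.1 equiv), Et3N (2.2 equiv), CH2Cl2, 0 °C to rt, 2 h
Reagents that add atoms: methyl chloroformate, COC(=O)Cl
Why: N-acylation of the liberated primary amine by a chloroformate (carbamate formation); the alkyne takes no part.

**Step 9**
Reactants: 19 methyl but-3-yn-1-ylcarbamate
Product: 20 methyl (3-iodobut-3-en-1-yl)carbamate
Conditions: NaI (1.5 equiv), Me3SiCl (1.5 equiv), H2O (0.75 equiv), MeCN, 0 °C to rt, 1.5 h; aq. Na2S2O3 work-up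
Reagents that add atoms: sodium iodide, [Na+].[I-]
Why: Markovnikov hydroiodination of a terminal alkyne by HI made in the flask gives the 2-iodo-1-alkene, and the methyl carbamate survives the short exposure at room temperature.

**Step 10**
Reactants: 20 methyl (3-iodobut-3-en-1-yl)carbamate; 17 (3R,5Z)-6-chloro-2-{4-[(2E)-hexa-2,5-dien-1-yl]-1,3-thiazol-2-yl}-2-methylhex-5-en-3-ol
Product: 22 methyl N-[(4Z,7R)-8-{4-[(2E)-hexa-2,5-dien-1-yl]-1,3-thiazol-2-yl}-7-hydroxy-8-methyl-3-methylidenenon-4-en-1-yl]carbamate, via alkenyl pinacol boronate 21 (not isolated)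
Conditions: 20 (1.5 equiv), B2pin2 (1.6 equiv), PdCl2(PPh3)2 (3 mol%), PPh3 (6 mol%), KOPh (2.3 equiv), toluene, 50 °C, 5 h; then 17 (1.0 equiv), Pd(OAc)2 (5 mol%), SPhos (10 mol%), 3 M aq. K3PO4, THF, 50 °C, 12 h
Reagents that add atoms: none
Why: Miyaura borylation of the alkenyl iodide followed in the same flask by Suzuki–Miyaura coupling (the borylation–coupling sequence to unsymmetrical 1,3-dienes); the electron-rich biaryl phosphine lets zerovalent palladium insert into the alkenyl C–Cl bond with retention, so the Z geometry and the untouched R carbinol pass into the target, and aqueous phosphate tolerates the free OH and NH.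

**Compound list**
1 | dimethylmalononitrile | CC(C)(C#N)C#N | starting material
2 | 2-cyano-2-methylpropanethioamide | CC(C)(C#N)C(N)=S | intermediate
3 | 1,3-dichloroacetone | ClCC(=O)CCl | starting material
4 | 2-[4-(chloromethyl)-4-hydroxy-4,5-dihydro-1,3-thiazol-2-yl]-2-methylpropanenitrile (racemic, formed in the flask) | CC(C)(C#N)C1=NC(O)(CCl)CS1 | intermediate
5 | 2-[4-(chloromethyl)-1,3-thiazol-2-yl]-2-methylpropanenitrile | CC(C)(C#N)c1nc(CCl)cs1 | intermediate
6 | pent-1-en-4-yne | C=CCC#C | starting material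
7 | chlorobis(cyclopentadienyl)[(1E)-penta-1,4-dien-1-yl]zirconium (formed in the flask; cyclopentadienyl rings drawn σ-bound) | C=CC/C=C/[Zr](Cl)(C1C=CC=C1)C1C=CC=C1 | intermediate
8 | 2-{4-[(2E)-hexa-2,5-dien-1-yl]-1,3-thiazol-2-yl}-2-methylpropanenitrile | C=CC/C=C/Cc1csc(C(C)(C)C#N)n1 | intermediate
9 | N-(diisobutylaluminio) aldimine of 10 (formed in the flask) | C=CC/C=C/Cc1csc(C(C)(C)C=N[Al](CC(C)C)CC(C)C)n1 | intermediate
10 | 2-{4-[(2E)-hexa-2,5-dien-1-yl]-1,3-thiazol-2-yl}-2-methylpropanal | C=CC/C=C/Cc1csc(C(C)(C)C=O)n1 | intermediate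
11 | dibutyl vinylboronate | C=CB(OCCCC)OCCCC | starting material
12 | (1R,2R)-1,2-dicyclohexylethane-1,2-diol | O[C@H](C1CCCCC1)[C@H](O)C1CCCCC1 | starting material
13 | (4R,5R)-4,5-dicyclohexyl-2-ethenyl-1,3,2-dioxaborolane | C=CB1O[C@H](C2CCCCC2)[C@@H](C2CCCCC2)O1 | intermediate
14 | lithium (4R,5R)-4,5-dicyclohexyl-2-(dichloromethyl)-2-ethenyl-1,3,2-dioxaborolan-2-uide (formed in the flask) | [Li+].C=C[B-]1(C(Cl)Cl)O[C@H](C2CCCCC2)[C@@H](C2CCCCC2)O1 | intermediate
15 | (4R,5R)-2-[(1S)-1-chloroprop-2-en-1-yl]-4,5-dicyclohexyl-1,3,2-dioxaborolane | C=C[C@@H](Cl)B1O[C@H](C2CCCCC2)[C@@H](C2CCCCC2)O1 | intermediate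
16 | (4R,5R)-4,5-dicyclohexyl-1,3,2-dioxaborolan-2-yl ether of 17 (formed in the flask) | C=CC/C=C/Cc1csc(C(C)(C)[C@H](OB2O[C@H](C3CCCCC3)[C@@H](C3CCCCC3)O2)C/C=C\Cl)n1 | intermediate
17 | (3R,5Z)-6-chloro-2-{4-[(2E)-hexa-2,5-dien-1-yl]-1,3-thiazol-2-yl}-2-methylhex-5-en-3-ol | C=CC/C=C/Cc1csc(C(C)(C)[C@H](O)C/C=C\Cl)n1 | intermediate
18 | but-3-yn-1-amine hydrochloride | C#CCC[NH3+].[Cl-] | starting material
19 | methyl but-3-yn-1-ylcarbamate | C#CCCNC(=O)OC | intermediate
20 | methyl (3-iodobut-3-en-1-yl)carbamate | C=C(I)CCNC(=O)OC | intermediate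
21 | methyl [3-(4,4,5,5-tetramethyl-1,3,2-dioxaborolan-2-yl)but-3-en-1-yl]carbamate (formed in the flask) | C=C(CCNC(=O)OC)B1OC(C)(C)C(C)(C)O1 | intermediate
22 | methyl N-[(4Z,7R)-8-{4-[(2E)-hexa-2,5-dien-1-yl]-1,3-thiazol-2-yl}-7-hydroxy-8-methyl-3-methylidenenon-4-en-1-yl]carbamate | C=CC/C=C/Cc1csc(C(C)(C)[C@H](O)C/C=C\C(=C)CCNC(=O)OC)n1 | target

**Total step count:** 10 steps.
**Longest linear sequence:** 6 steps (1, 2, 3, 4, 7, 10).

**Three steps most likely to fail**

**Step 7.** The aldehyde is neopentyl-like, so the addition may be slow. During a long reaction 15 can epimerise or suffer an allylic chloride shift, which would erode the ee and the Z:E ratio.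
- The fallback sets out from 10 and comes back at 17. It keeps the homoenolate bond construction but sets the stereocentre by a ketone reduction.
- Commercial 2-(dichloromethyl)-4,4,5,5-tetramethyl-1,3,2-dioxaborolane is treated with CH2=CHMgBr and ZnCl2 in THF (−78 °C to rt). This gives racemic 2-(1-chloroprop-2-en-1-yl)-4,4,5,5-tetramethyl-1,3,2-dioxaborolane F1.
- F1 is smaller and has no stereochemical purity to lose, so it can be used neat, in threefold excess and at 40 °C with 10. After the triethanolamine work-up this gives racemic (5Z)-6-chloro-2-{4-[(2E)-hexa-2,5-dien-1-yl]-1,3-thiazol-2-yl}-2-methylhex-5-en-3-ol F2.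
- Dess–Martin oxidation (NaHCO3-buffered CH2Cl2, 0 °C) gives (5Z)-6-chloro-2-{4-[(2E)-hexa-2,5-dien-1-yl]-1,3-thiazol-2-yl}-2-methylhex-5-en-3-one F3.
- Corey–Bakshi–Shibata reduction with the (S)-methyl oxazaborolidine and catecholborane (toluene, −78 °C) then returns 17. These conditions leave the alkenes alone and distinguish the quaternary side from the CH2 side.

**Step 10.** The unactivated Z chloroalkene may insert slowly. That would leave 21 open to protodeboronation or homocoupling, and the alkenylpalladium species open to closure onto the free OH to give a dihydrofuran.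
- The fallback sets out from 17 and comes back at 22, with the roles of the two partners exchanged.
- 17 is borylated (B2pin2, Pd2(dba)3, XPhos, KOAc, dioxane, 80 °C) to (3R,5Z)-2-{4-[(2E)-hexa-2,5-dien-1-yl]-1,3-thiazol-2-yl}-2-methyl-6-(4,4,5,5-tetramethyl-1,3,2-dioxaborolan-2-yl)hex-5-en-3-ol F4. Its boron is held by the neighbouring hydroxyl group.
- F4 is then coupled at room temperature with the far more reactive iodide 20 (PdCl2(dppf), aq. K3PO4, THF) to give 22.

**Step 3.** Three things can go wrong: hydrozirconation of the alkene may compete, transmetalation from zirconium may be slow, and 5 can self-quaternise while it waits.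
- The fallback sets out from 5 and comes back at 8. It builds the skipped diene from a two-carbon linchpin instead of the enyne.
- Stille coupling of 5 with (E)-1,2-bis(tributylstannyl)ethene (Pd2(dba)3, P(2-furyl)3, THF, 50 °C) gives 2-methyl-2-{4-[(2E)-3-(tributylstannyl)prop-2-en-1-yl]-1,3-thiazol-2-yl}propanenitrile F5.
- A second Stille coupling of F5 with allyl bromide (same catalyst, DMF, rt) gives 8.

**Further compounds**
F1 | step 7 | racemic 2-(1-chloroprop-2-en-1-yl)-4,4,5,5-tetramethyl-1,3,2-dioxaborolane | C=CC(Cl)B1OC(C)(C)C(C)(C)O1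
F2 | step 7 | racemic (5Z)-6-chloro-2-{4-[(2E)-hexa-2,5-dien-1-yl]-1,3-thiazol-2-yl}-2-methylhex-5-en-3-ol | C=CC/C=C/Cc1csc(C(C)(C)C(O)C/C=C\Cl)n1
F3 | step 7 | (5Z)-6-chloro-2-{4-[(2E)-hexa-2,5-dien-1-yl]-1,3-thiazol-2-yl}-2-methylhex-5-en-3-one | C=CC/C=C/Cc1csc(C(C)(C)C(=O)C/C=C\Cl)n1
F4 | step 10 | (3R,5Z)-2-{4-[(2E)-hexa-2,5-dien-1-yl]-1,3-thiazol-2-yl}-2-methyl-6-(4,4,5,5-tetramethyl-1,3,2-dioxaborolan-2-yl)hex-5-en-3-ol | C=CC/C=C/Cc1csc(C(C)(C)[C@H](O)C/C=C\B2OC(C)(C)C(C)(C)O2)n1
F5 | step 3 | 2-methyl-2-{4-[(2E)-3-(tributylstannyl)prop-2-en-1-yl]-1,3-thiazol-2-yl}propanenitrile | CCCC[Sn](CCCC)(CCCC)/C=C/Cc1csc(C(C)(C)C#N)n1
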